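**Assumptions (one line):** (S)-(–)-pulegone is purchased or made from (S)-citronellal; the target is drawn as the free bis(hydrogen sulfate) but isolated as its sodium salt; all diastereoselectivities below are substrate-controlled from the pulegone stereocentres and are predicted, not demonstrated.

## Retrosynthetic overview
1. The target is the bis-sulfate of the hydroquinone. That comes from the dimethyl ether **25**, which is built from a head decalin and a tail decalin joined by the C4–CH2CH2–C9′ linker.
2. Head decalin: (R)-pulegone, two α′-alkylations (C9 quaternary), isopropylidene removal, then a **Claisen rearrangement** of the ketone-derived allyl enol ether. This builds the C4 quaternary centre and the linker. A carbonyl-ene cyclisation then closes ring A and sets Δ5 and H-10.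
3. Tail decalin: (S)-pulegone is α′-methylated, then alkylated at C9′ with the head iodide. Vinyl cuprate addition gives the gem-dimethyl C4′ and an equilibrated C5′. Hydroformylation and keto-aldehyde McMurry close ring A (Δ1′(10′)).
4. Ring order: head ring B (pulegone), head ring A (Claisen then ene), tail ring B (pulegone), tail ring A (McMurry).

## Route

**Step 1**
Reactants: 1 (4-hydroxybutan-2-one)
Product: 2 (4-(TBDPSO)butan-2-one)
Conditions: TBDPSCl, imidazole, DMF, rt
Reagents that add atoms: TBDPSCl, CC(C)(C)[Si](Cl)(c1ccccc1)c1ccccc1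
Why: Selective silylation of the primary alcohol gives an acid-stable linker precursor.

**Step 2**
Reactants: 2, 3 (triethyl phosphonoacetate)
Product: 4 (ethyl (E)-5-(TBDPSO)-3-methylpent-2-enoate)
Conditions: NaH, THF, 0 °C→rt; separate the E isomer
Reagents that add atoms: none
Why: Horner–Wadsworth–Emmons olefination of the methyl ketone, with the ester trans to the larger chain.

**Step 3**
Reactants: 4
Product: 5 ((E)-5-(TBDPSO)-3-methylpent-2-en-1-ol)
Conditions: DIBAL-H (2.5 equiv), CH2Cl2, –78 °C
Reagents that add atoms: none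
Why: DIBAL reduces the conjugated ester to the allylic alcohol and leaves the silyl ether and alkene geometry intact.

**Step 4**
Reactants: 6 ((R)-pulegone), 7 (2-(bromomethyl)-1,4-dimethoxybenzene)
Product: 8 (6-(2,5-dimethoxybenzyl)pulegone; C6 epimers)
Conditions: LDA, THF, –78 °C; add 7; warm to 0 °C
Reagents that add atoms: none
Why: The other α-carbon of pulegone is sp², so only C6 (target C9) is deprotonated, and the benzyl group enters trans to the C5 methyl. The epimer mixture is irrelevant because the next step re-enolises C6.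

**Step 5**
Reactants: 8
Product: 9 (6-benzyl-6-methylpulegone)
Conditions: LDA, THF/HMPA, –78 °C→rt; MeI
Reagents that add atoms: MeI, CI
Why: In the tetrasubstituted enolate the C8 methyl is pseudo-axial, so MeI attacks anti to it. The methyl ends trans and the benzyl cis to the C8 methyl, setting C8/C9 as in the target from the single pulegone stereocentre.

**Step 6**
Reactants: 9
Product: 10 (2-(2,5-dimethoxybenzyl)-2,3-dimethylcyclohexanone; benzyl cis to the 3-Me)
Conditions: 2 M aq. HCl/THF 1:1, reflux
Reagents that add atoms: water, O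
Why: Conjugate hydration followed by retro-aldol removes acetone, so the isopropylidene served only as a regio-directing group. The only α-H left is at C5, which makes the next enolisation regiospecific.

**Step 7**
Reactants: 10, 5
Product: 11 (C4 quaternary ketone with vinyl and CH2CH2OTBDPS; C5 epimerisable)
Conditions: 5 (3 equiv), TsOH (cat.), toluene, Dean–Stark reflux; then o-xylene, 190 °C, sealed tube
Reagents that add atoms: none
Why: The allyl enol ether formed toward C5 undergoes a chair-like Claisen [3,3]-sigmatropic rearrangement. This forms the C5–C4 bond and the quaternary centre, with the allyl unit delivered anti to the axial C9 substituent and the (E)-alkene defining C4. (C4 configuration is predicted, not demonstrated.)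

**Step 8**
Reactants: 11
Product: 12 (vinyl triflate C10(OTf)=C5)
Conditions: Tf2O, 2,6-di-tert-butyl-4-methylpyridine, DCE, 80 °C
Reagents that add atoms: Tf2O, O=S(=O)(C(F)(F)F)OS(=O)(=O)C(F)(F)F
Why: Non-basic triflation of the hindered ketone can only go toward C5, and this also removes the C5 stereocentre.

**Step 9**
Reactants: 12
Product: 13 (ring alkene C10H=C5)
Conditions: Pd(OAc)2, PPh3, HCO2H, Et3N, DMF, 60 °C
Reagents that add atoms: none
Why: Pd-catalysed formate reduction of the vinyl triflate gives the trisubstituted cyclohexene needed for the ene cyclisation.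

**Step 10**
Reactants: 13
Product: 14 (aldehyde C4–CH2CH2CHO)
Conditions: Rh(CO)2(acac), PPh3, CO/H2 (1:1, 40 bar), toluene, 80 °C
Reagents that add atoms: CO, [C-]#[O+]
Why: Rh hydroformylation of the terminal vinyl is linear-selective, and the hindered trisubstituted ring alkene is untouched. The new carbon becomes C1.

**Step 11**
Reactants: 14
Product: 15 (ring-A alcohol with Δ5, H-10 and 1-OH; C1 epimers)
Conditions: Me2AlCl, CH2Cl2, –78→0 °C
Reagents that add atoms: none
Why: Intramolecular carbonyl-ene reaction closes the six-membered ring by bonding C1 to C10 (Markovnikov, tertiary C5 terminus) with H transferred from C6. This gives the Δ5(6) alkene and H-10, whose configuration is controlled by the chair-like TS relative to C4.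

**Step 12**
Reactants: 15
Product: 16 (S-methyl xanthate)
Conditions: NaH, CS2, THF, 0 °C; then MeI
Reagents that add atoms: CS2, S=C=S; MeI, CI
Why: This activates the secondary alcohol for radical deoxygenation.

**Step 13**
Reactants: 16
Product: 17 (C1-deoxygenated TBDPS ether)
Conditions: Bu3SnH, AIBN, toluene, 110 °C
Reagents that add atoms: none
Why: Barton–McCombie deoxygenation leaves the C5=C6 alkene and all stereocentres intact.

**Step 14**
Reactants: 17
Product: 18 (primary alcohol)
Conditions: TBAF, THF, rt
Reagents that add atoms: none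
Why: Fluoride cleaves the silyl ether only.

**Step 15**
Reactants: 18
Product: 19 (head iodide, C4–CH2CH2I)
Conditions: I2, PPh3, imidazole, CH2Cl2, 0 °C→rt
Reagents that add atoms: I2, II
Why: Appel iodination of the primary alcohol gives the alkylating agent.

**Step 16**
Reactants: 20 ((S)-pulegone)
Product: 21 ((S)-6-methylpulegone; C6 epimers)
Conditions: LDA, THF, –78 °C; MeI
Reagents that add atoms: MeI, CI
Why: α′-Methylation is regiospecific and trans to the C5 methyl, as in step 4.

**Step 17**
Reactants: 21, 19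
Product: 22 (C9′ quaternary enone coupled to the head)
Conditions: LDA, THF, –78 °C; add 19 and HMPA; warm to rt
Reagents that add atoms: none
Why: Re-enolisation gives the tetrasubstituted enolate, whose C8′ methyl is pseudo-axial. The primary iodide enters anti to it, giving chain α and Me-9′ β as in the target.

**Step 18**
Reactants: 22
Product: 23 (C4′ gem-dimethyl/vinyl ketone)
Conditions: vinylMgBr, CuBr·SMe2, TMSCl, THF, –40 °C; then NaOMe, MeOH, rt
Reagents that add atoms: vinylmagnesium bromide, C=C[Mg]Br
Why: Cuprate 1,4-addition to the β,β-dimethyl enone forms the gem-dimethyl centre. Base then equilibrates the only epimerisable centre, C5′, to the isomer with C4′ equatorial, which is the target configuration.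

**Step 19**
Reactants: 23
Product: 24 (keto-aldehyde)
Conditions: Rh(CO)2(acac), PPh3, CO/H2 (1:1, 40 bar), toluene, 80 °C
Reagents that add atoms: CO, [C-]#[O+]
Why: Linear-selective hydroformylation again; the trisubstituted Δ5 alkene and aryl ethers survive.

**Step 20**
Reactants: 24
Product: 25 (bis(methyl ether) of the target)
Conditions: TiCl3(DME)1.5, Zn–Cu, DME, reflux
Reagents that add atoms: none
Why: Intramolecular keto-aldehyde McMurry coupling closes the tail ring A and forms the trisubstituted Δ1′(10′) alkene directly, without touching C5′.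

**Step 21**
Reactants: 25
Product: 26 (hydroquinone)
Conditions: BBr3, CH2Cl2, –78→0 °C; aq. NaHCO3
Reagents that add atoms: none
Why: Aryl methyl ether cleavage, run cold and brief to spare the alkenes; the air-sensitive hydroquinone is used immediately.

**Step 22**
Reactants: 26
Product: 27 (target)
Conditions: SO3·pyridine, pyridine, 0 °C→rt; ion exchange
Reagents that add atoms: sulfur trioxide–pyridine, O=S(=O)=O.c1ccncc1
Why: Both phenols are O-sulfated to the aryl hydrogen sulfates, and all C-stereocentres are untouched.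

## Compound list

| # | Name | SMILES | Role |
|---|---|---|---|
| 1 | 4-hydroxybutan-2-one | CC(=O)CCO | starting material |
| 2 | 4-(TBDPSO)butan-2-one | CC(=O)CCO[Si](c1ccccc1)(c1ccccc1)C(C)(C)C | intermediate |
| 3 | triethyl phosphonoacetate | CCOC(=O)CP(=O)(OCC)OCC | starting material |
| 4 | ethyl (E)-5-(TBDPSO)-3-methylpent-2-enoate | CCOC(=O)/C=C(/CCO[Si](c3ccccc3)(c3ccccc3)C(C)(C)C)C | intermediate |
| 5 | (E)-5-(TBDPSO)-3-methylpent-2-en-1-ol | OC/C=C(/CCO[Si](c3ccccc3)(c3ccccc3)C(C)(C)C)C | intermediate |
| 6 | (R)-(+)-pulegone | C[C@@H]1CCC(=C(C)C)C(=O)C1 | starting material |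
| 7 | 2-(bromomethyl)-1,4-dimethoxybenzene | COc1ccc(OC)c(CBr)c1 | starting material |
| 8 | 6-(2,5-dimethoxybenzyl)-(R)-pulegone (C6 epimers) | C[C@@H]1CCC(=C(C)C)C(=O)C1Cc1cc(OC)ccc1OC | intermediate |
| 9 | 6-benzyl-6-methyl-(R)-pulegone (quaternary C6) | C[C@@H]1CCC(=C(C)C)C(=O)[C@]1(C)Cc1cc(OC)ccc1OC | intermediate |
| 10 | 2-(2,5-dimethoxybenzyl)-2,3-dimethylcyclohexanone | C[C@@H]1CCCC(=O)[C@]1(C)Cc1cc(OC)ccc1OC | intermediate |
| 11 | Claisen product (C4 quaternary ketone) | C[C@@H]1CCC([C@](C=C)(C)CCO[Si](c3ccccc3)(c3ccccc3)C(C)(C)C)C(=O)[C@]1(C)Cc1cc(OC)ccc1OC | intermediate |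
| 12 | vinyl triflate | C[C@@H]1CCC(=C(OS(=O)(=O)C(F)(F)F)[C@]1(C)Cc1cc(OC)ccc1OC)[C@](C=C)(C)CCO[Si](c3ccccc3)(c3ccccc3)C(C)(C)C | intermediate |
| 13 | cyclohexene | C[C@@H]1CCC(=C[C@]1(C)Cc1cc(OC)ccc1OC)[C@](C=C)(C)CCO[Si](c3ccccc3)(c3ccccc3)C(C)(C)C | intermediate |
| 14 | aldehyde | C[C@@H]1CCC(=C[C@]1(C)Cc1cc(OC)ccc1OC)[C@](CCC=O)(C)CCO[Si](c3ccccc3)(c3ccccc3)C(C)(C)C | intermediate |
| 15 | ene alcohol (C1 epimers) | C[C@@H]1CC=C2[C@@H](C(O)CC[C@@]2(C)CCO[Si](c3ccccc3)(c3ccccc3)C(C)(C)C)[C@]1(C)Cc1cc(OC)ccc1OC | intermediate |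
| 16 | xanthate | C[C@@H]1CC=C2[C@@H](C(OC(=S)SC)CC[C@@]2(C)CCO[Si](c3ccccc3)(c3ccccc3)C(C)(C)C)[C@]1(C)Cc1cc(OC)ccc1OC | intermediate |
| 17 | deoxygenated silyl ether | C[C@@H]1CC=C2[C@@H](CCC[C@@]2(C)CCO[Si](c3ccccc3)(c3ccccc3)C(C)(C)C)[C@]1(C)Cc1cc(OC)ccc1OC | intermediate |
| 18 | primary alcohol | C[C@@H]1CC=C2[C@@H](CCC[C@@]2(C)CCO)[C@]1(C)Cc1cc(OC)ccc1OC | intermediate |
| 19 | head iodide | C[C@@H]1CC=C2[C@@H](CCC[C@@]2(C)CCI)[C@]1(C)Cc1cc(OC)ccc1OC | intermediate |
| 20 | (S)-(–)-pulegone | C[C@H]1CCC(=C(C)C)C(=O)C1 | starting material |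
| 21 | (S)-6-methylpulegone (C6 epimers) | C[C@H]1CCC(=C(C)C)C(=O)C1C | intermediate |
| 22 | coupled enone | C[C@@H]1CC=C2[C@@H](CCC[C@@]2(C)CC[C@@]2(C)C(=O)C(=C(C)C)CC[C@@H]2C)[C@]1(C)Cc1cc(OC)ccc1OC | intermediate |
| 23 | gem-dimethyl/vinyl ketone | C[C@@H]1CC=C2[C@@H](CCC[C@@]2(C)CC[C@@]2(C)C(=O)[C@@H](C(C)(C)C=C)CC[C@@H]2C)[C@]1(C)Cc1cc(OC)ccc1OC | intermediate |
| 24 | keto-aldehyde | C[C@@H]1CC=C2[C@@H](CCC[C@@]2(C)CC[C@@]2(C)C(=O)[C@@H](C(C)(C)CCC=O)CC[C@@H]2C)[C@]1(C)Cc1cc(OC)ccc1OC | intermediate |
| 25 | hydroquinone bis(methyl ether) | C[C@@H]1CC=C2[C@@H](CCC[C@@]2(C)CC[C@@]2(C)C3=CCCC(C)(C)[C@H]3CC[C@@H]2C)[C@]1(C)Cc1cc(OC)ccc1OC | intermediate |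
| 26 | hydroquinone | C[C@@H]1CC=C2[C@@H](CCC[C@@]2(C)CC[C@@]2(C)C3=CCCC(C)(C)[C@H]3CC[C@@H]2C)[C@]1(C)Cc1cc(O)ccc1O | intermediate |
| 27 | target | C[C@@H]1CC=C2[C@@H](CCC[C@@]2(C)CC[C@@]2(C)C3=CCCC(C)(C)[C@H]3CC[C@@H]2C)[C@]1(C)Cc1cc(OS(=O)(=O)O)ccc1OS(=O)(=O)O | target |

**Total steps:** 22. **Longest linear sequence:** 18 (6 → 8 → … → 19 → 22 → … → 27).

**Three steps most likely to fail:**
1. **Step 7 (ketone enol-ether Claisen):** the vicinal tertiary–quaternary bond forms in modest yield and C4 diastereoselectivity is only predicted. *Fallback:* build C4 by conjugate addition of the linker cuprate to a β-methyl Δ4-6-keto enone (ring A from a Robinson annulation), then convert the enolate to the enol triflate and reduce it to reinstall Δ5.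
2. **Step 17 (hindered enolate alkylation forming C9′):** the primary iodide is slow to react with a tetrasubstituted enolate. *Fallback:* α-brominate 21 at C9′ and run a Ni-catalysed reductive cross-coupling with iodide 19. Alternatively, disconnect the Ca–Cb bond instead, using cross-metathesis of two vinyl-bearing quaternary fragments followed by hydrogenation.
3. **Step 20 (McMurry at a ketone flanked by two quaternary-substituted carbons):** the coupling may fail or give pinacol. *Fallback:* in step 18 add allyl instead of vinyl, then use Wacker oxidation, intramolecular aldol condensation to the Δ1′(10′)-2′-enone, and Luche reduction/xanthate/Bu3SnH deoxygenation to re-form the trisubstituted alkene.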